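**Retrosynthetic overview**

- Feature: in the 5,6,7,8-tetrahydrochromone, C5 and C6 are neighbouring carbinol carbons and C5 sits on C4a of the γ-pyranone ring, so the carbocycle is cut at C5–C6 back to two aldehydes; the threo C7/C8 pair is the diol of D-tartrate.
- Target 31 ⇐ acid-induced bridge closure C5–O–C7' ⇐ debenzylated triol-phenol 30 ⇐ cis-5,6-diol 29 ⇐ SmI2 pinacol cyclisation ⇐ dialdehyde 28.
- 28 ⇐ reduction of both thioesters of pyranone 27 ⇐ β-keto thioester 24 + alkynoic acid 12 (C-acylation, then 6-endo oxa-Michael closure of the γ-pyranone).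
- 24 ⇐ dimethyl D-tartrate 13: O8 benzyl ether; C7–OAr by two Mitsunobu inversions (net retention) with chromone phenol 7; the two carboxyls are told apart by boric acid esterification.
- Ring order: chromone ring of the lower unit (step 2), γ-pyranone (step 17), carbocycle (step 19), bridging dioxa ring (step 21).

Key step: step 19

Remark: the target is taken as the (5R,6S,7R,8S) compound of the given SMILES. Ar = 7-(benzyloxy)-4-oxo-2-(2-phenylethyl)-4H-chromen-6-yl. Steps 1–3 and 4–6 make the two side fragments and steps 7–21 are the main line. Dialdehyde 28 is used crude. The C7 aryl ether is made by Mitsunobu reaction on an α-hydroxy ester (inversion), so C7 is inverted once beforehand, and C6 and C5 are carried as thioesters so that no hydride reagent meets the chromone.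

**Step 1**
Reactants: 1 5'-bromo-2',4'-dihydroxyacetophenone
Product: 2 1-[4-(benzyloxy)-5-bromo-2-hydroxyphenyl]ethan-1-one
Conditions: BnBr (1.05 equiv), K2CO3, acetone, reflux
Reagents that add atoms: benzyl bromide, BrCc1ccccc1
Why: Williamson etherification in which the 2-hydroxyl is held in a hydrogen bond to the acetyl group, so only the more acidic 4-hydroxyl is alkylated.

**Step 2**
Reactants: 2 1-[4-(benzyloxy)-5-bromo-2-hydroxyphenyl]ethan-1-one; 3 ethyl 3-phenylpropanoate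
Product: 5 7-(benzyloxy)-6-bromo-2-(2-phenylethyl)-4H-chromen-4-one, via 1,3-diketone 4 (not isolated)
Conditions: NaH (4 equiv), THF, reflux; then conc. HCl, MeOH, 60 °C
Reagents that add atoms: none
Why: Crossed Claisen condensation of the acetophenone enolate with the ester followed by acid-catalysed cyclodehydration, the usual route to 2-(2-phenylethyl)chromones.

**Step 3**
Reactants: 5 7-(benzyloxy)-6-bromo-2-(2-phenylethyl)-4H-chromen-4-one
Product: 7 7-(benzyloxy)-6-hydroxy-2-(2-phenylethyl)-4H-chromen-4-one, via pinacol boronate 6 (not isolated)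
Conditions: B2pin2, PdCl2(dppf) (5 mol%), KOAc, 1,4-dioxane, 90 °C; then NaBO3·4H2O, THF/H2O, rt
Reagents that add atoms: sodium perborate, [Na+].[Na+].O[B-]1(O)OO[B-](O)(O)OO1 (phenol oxygen); bis(pinacolato)diboron, CC1(C)OB(OC1(C)C)B1OC(C)(C)C(C)(C)O1 (boryl group of 6 only)
Why: Miyaura borylation of the aryl bromide and oxidative C–B to C–O exchange should give the phenol without base strong enough to open the chromone.

**Step 4**
Reactants: 8 4-methoxybenzyl bromide; 9 1-(trimethylsilyl)propyne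
Product: 10 [4-(4-methoxyphenyl)but-1-yn-1-yl]trimethylsilane
Conditions: 9, n-BuLi, THF, −78 °C; then 8, −78 °C → rt
Reagents that add atoms: none
Why: Propargylic lithiation of the silylpropyne and SN2 alkylation by the benzylic bromide, with the silyl group blocking the acetylenic terminus.

**Step 5**
Reactants: 10 [4-(4-methoxyphenyl)but-1-yn-1-yl]trimethylsilane
Product: 11 1-(but-3-yn-1-yl)-4-methoxybenzene
Conditions: K2CO3 (0.2 equiv), MeOH, rt
Reagents that add atoms: none
Why: Base-catalysed methanolysis of the alkynyl C–Si bond (protodesilylation).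

**Step 6**
Reactants: 11 1-(but-3-yn-1-yl)-4-methoxybenzene
Product: 12 5-(4-methoxyphenyl)pent-2-ynoic acid
Conditions: n-BuLi, THF, −78 °C; CO2; then 1 M HCl
Reagents that add atoms: carbon dioxide, O=C=O
Why: Carboxylation of the lithium acetylide.

**Step 7**
Reactants: 13 dimethyl D-tartrate
Product: 14 dimethyl (2S,3S)-2-(benzyloxy)-3-hydroxybutanedioate
Conditions: Ag2O (1.5 equiv), BnBr (1.1 equiv), CH2Cl2, rt, dark
Reagents that add atoms: benzyl bromide, BrCc1ccccc1
Why: Silver oxide-mediated Williamson monobenzylation of a C2-symmetric diol, in which both hydroxyls are equivalent and no stereocentre is touched; the ether oxygen becomes O8.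

**Step 8**
Reactants: 14 dimethyl (2S,3S)-2-(benzyloxy)-3-hydroxybutanedioate
Product: 15 dimethyl (2S,3R)-2-(benzyloxy)-3-[(4-nitrobenzoyl)oxy]butanedioate
Conditions: 4-nitrobenzoic acid, PPh3, DIAD, THF, 0 °C → rt
Reagents that add atoms: 4-nitrobenzoic acid, OC(=O)c1ccc(cc1)[N+](=O)[O-]
Why: Mitsunobu esterification in which the carboxylate displaces the activated α-oxyphosphonium group by SN2, inverting C3 (the future C7) to R so that the second inversion in step 12 restores the D-tartrate configuration.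

**Step 9**
Reactants: 15 dimethyl (2S,3R)-2-(benzyloxy)-3-[(4-nitrobenzoyl)oxy]butanedioate
Product: 16 (2S,3R)-2-(benzyloxy)-3-hydroxybutanedioic acid
Conditions: LiOH·H2O (4 equiv), THF/H2O, 0 °C → rt; HCl to pH 2, 4-nitrobenzoic acid filtered off
Reagents that add atoms: lithium hydroxide, [Li+].[OH-] (carboxyl oxygens)
Why: Saponification of all three esters by acyl–oxygen cleavage, which leaves both stereocentres untouched.

**Step 10**
Reactants: 16 (2S,3R)-2-(benzyloxy)-3-hydroxybutanedioic acid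
Product: 17 (2S,3R)-2-(benzyloxy)-3-hydroxy-4-methoxy-4-oxobutanoic acid
Conditions: B(OH)3 (20 mol%), MeOH, rt
Reagents that add atoms: methanol, CO
Why: Boric acid-catalysed chemoselective esterification of α-hydroxy carboxylic acids, in which only the carboxyl next to the free hydroxyl (C6) is activated as a cyclic borate and the α-benzyloxy carboxyl (C8a) stays free.

**Step 11**
Reactants: 17 (2S,3R)-2-(benzyloxy)-3-hydroxy-4-methoxy-4-oxobutanoic acid
Product: 18 1-tert-butyl 4-methyl (2S,3R)-2-(benzyloxy)-3-hydroxybutanedioate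
Conditions: tert-butyl 2,2,2-trichloroacetimidate (2 equiv), CH2Cl2/cyclohexane, rt
Reagents that add atoms: tert-butyl 2,2,2-trichloroacetimidate, CC(C)(C)OC(=N)C(Cl)(Cl)Cl
Why: tert-Butyl ester formation with the imidate, which the carboxylic acid itself protonates, so the secondary alcohol is not alkylated in the absence of a Lewis acid.

**Step 12**
Reactants: 18 1-tert-butyl 4-methyl (2S,3R)-2-(benzyloxy)-3-hydroxybutanedioate; 7 7-(benzyloxy)-6-hydroxy-2-(2-phenylethyl)-4H-chromen-4-one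
Product: 19 1-tert-butyl 4-methyl (2S,3S)-2-(benzyloxy)-3-(ArO)butanedioate
Conditions: PPh3, DIAD, toluene, 0 °C → rt
Reagents that add atoms: none
Why: Mitsunobu aryl ether synthesis on an α-hydroxy ester, in which the phenoxide displaces the oxyphosphonium group by SN2 and inverts C3 back to S, giving the threo C8/C7 relationship of the target.

**Step 13**
Reactants: 19 1-tert-butyl 4-methyl (2S,3S)-2-(benzyloxy)-3-(ArO)butanedioate
Product: 20 (2S,3S)-3-(benzyloxy)-4-tert-butoxy-2-(ArO)-4-oxobutanoic acid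
Conditions: LiOH·H2O (1.5 equiv), THF/H2O, 0 °C; then dilute HCl to pH 3
Reagents that add atoms: lithium hydroxide, [Li+].[OH-] (carboxyl oxygen)
Why: Saponification of the activated α-aryloxy methyl ester at 0 °C, to which the tert-butyl ester is inert and at which the chromone should not be opened.

**Step 14**
Reactants: 20 (2S,3S)-3-(benzyloxy)-4-tert-butoxy-2-(ArO)-4-oxobutanoic acid
Product: 21 tert-butyl (2S,3S)-2-(benzyloxy)-3-(ArO)-4-(ethylsulfanyl)-4-oxobutanoate
Conditions: EtSH (3 equiv), EDC·HCl, DMAP (0.1 equiv), CH2Cl2, 0 °C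
Reagents that add atoms: ethanethiol, CCS
Why: Steglich-type carbodiimide thioesterification, which turns C6 into the S-ethyl thioester that is reduced to the aldehyde in step 18.

**Step 15**
Reactants: 21 tert-butyl (2S,3S)-2-(benzyloxy)-3-(ArO)-4-(ethylsulfanyl)-4-oxobutanoate
Product: 22 (2S,3S)-2-(benzyloxy)-3-(ArO)-4-(ethylsulfanyl)-4-oxobutanoic acid
Conditions: TFA/CH2Cl2 (1:3), 0 °C → rt
Reagents that add atoms: none
Why: Acidolysis of the tert-butyl ester with loss of isobutene, to which the thioester, the benzyl ethers and the chromone are stable.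

**Step 16**
Reactants: 22 (2S,3S)-2-(benzyloxy)-3-(ArO)-4-(ethylsulfanyl)-4-oxobutanoic acid
Product: 24 S,S'-diethyl (2S,3S)-3-(benzyloxy)-2-(ArO)-4-oxohexanebis(thioate), via acyl Meldrum's acid 23 (not isolated)
Conditions: Meldrum's acid, EDC·HCl, DMAP, CH2Cl2, 0 °C → rt; then EtSH, toluene, 80 °C
Reagents that add atoms: Meldrum's acid, CC1(C)OC(=O)CC(=O)O1; ethanethiol, CCS
Why: C-acylation of Meldrum's acid, thermal fragmentation to the acylketene and capture by the thiol, the standard homologation of an acid to a β-keto thioester, which adds C4a and C5.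

**Step 17**
Reactants: 24 S,S'-diethyl (2S,3S)-3-(benzyloxy)-2-(ArO)-4-oxohexanebis(thioate); 12 5-(4-methoxyphenyl)pent-2-ynoic acid
Product: 27 S-ethyl 2-[(1S,2S)-1-(benzyloxy)-2-(ArO)-3-(ethylsulfanyl)-3-oxopropyl]-6-[2-(4-methoxyphenyl)ethyl]-4-oxo-4H-pyran-3-carbothioate, via acid chloride 25 (not isolated), via triacylmethane 26 (not isolated)
Conditions: 12, (COCl)2, DMF (cat.), CH2Cl2, 0 °C → rt; then 24, MgCl2, pyridine, CH2Cl2, 0 °C → rt; then TsOH·H2O (10 mol%), rt
Reagents that add atoms: oxalyl chloride, ClC(=O)C(Cl)=O (chlorine of 25 only)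
Why: C-acylation of the magnesium chelate of the β-keto thioester by the alkynoyl chloride, followed by 6-endo-dig oxa-Michael addition of the C8a enol oxygen to the ynone, closes the γ-pyranone ring with the thioester at C4a.

**Step 18**
Reactants: 27 S-ethyl 2-[(1S,2S)-1-(benzyloxy)-2-(ArO)-3-(ethylsulfanyl)-3-oxopropyl]-6-[2-(4-methoxyphenyl)ethyl]-4-oxo-4H-pyran-3-carbothioate
Product: 28 2-[(1S,2S)-1-(benzyloxy)-2-(ArO)-3-oxopropyl]-6-[2-(4-methoxyphenyl)ethyl]-4-oxo-4H-pyran-3-carbaldehyde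
Conditions: Et3SiH (8 equiv), 10% Pd/C, acetone, rt; filtered, concentrated, used at once
Reagents that add atoms: none
Why: Fukuyama reduction, in which zerovalent palladium inserts into both C(acyl)–S bonds and the silane delivers hydride, should give both aldehydes under neutral conditions that avoid enolisation at C7 and β-elimination of the C8 benzyloxy group.

**Step 19**
Reactants: 28 2-[(1S,2S)-1-(benzyloxy)-2-(ArO)-3-oxopropyl]-6-[2-(4-methoxyphenyl)ethyl]-4-oxo-4H-pyran-3-carbaldehyde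
Product: 29 (5S,6S,7R,8S)-8-(benzyloxy)-7-(ArO)-5,6-dihydroxy-2-[2-(4-methoxyphenyl)ethyl]-5,6,7,8-tetrahydro-4H-chromen-4-one
Conditions: SmI2 (3 equiv, 0.1 M in THF), t-BuOH (3 equiv), THF, −78 → −20 °C, slow addition of 28; aq. NaHCO3
Reagents that add atoms: none
Why: Divalent samarium transfers one electron to the C5 aldehyde, which is conjugated with the pyranone and is the easier carbonyl to reduce, and the ketyl carbon adds to the C6 aldehyde before a second electron gives the diolate of trivalent samarium; the closest known reaction is the SmI2 pinacol cyclisation of sugar-derived 1,6-dialdehydes to cyclohexane-1,2-diols. The new C5–C6 bond closes the six-membered carbocycle (C5, C4a, C8a, C8, C7, C6) in a 6-exo-trig mode. C6 is controlled by C7: in the samarium-bridged transition state the C6 oxygen lies anti to the C7 aryloxy group, which should give 6S with the hydroxyl trans to the aryl ether, while C5 is placed cis to the C6 oxygen by the same samarium bridge (5S) and need not be controlled because step 21 resets it. The step needs the first electron to go to C5 and not to C6, where an α-aryloxy ketyl could expel aryloxide, and it needs ring closure to outrun a second reduction that could expel the C8 benzyloxy group; the conjugation of C5 secures the first, and low temperature with slow addition of 28 to excess SmI2 and t-BuOH should secure the second.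

**Step 20**
Reactants: 29 (5S,6S,7R,8S)-8-(benzyloxy)-7-(ArO)-5,6-dihydroxy-2-[2-(4-methoxyphenyl)ethyl]-5,6,7,8-tetrahydro-4H-chromen-4-one
Product: 30 (5S,6S,7R,8S)-5,6,8-trihydroxy-7-{[7-hydroxy-4-oxo-2-(2-phenylethyl)-4H-chromen-6-yl]oxy}-2-[2-(4-methoxyphenyl)ethyl]-5,6,7,8-tetrahydro-4H-chromen-4-one
Conditions: H2 (1 atm), 10% Pd/C, EtOAc/THF, rt
Reagents that add atoms: none
Why: Hydrogenolysis of the aryl and the alkyl benzyl ether, which should be faster than reduction of the γ-pyranone and chromone rings.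

**Step 21**
Reactants: 30 (5S,6S,7R,8S)-5,6,8-trihydroxy-7-{[7-hydroxy-4-oxo-2-(2-phenylethyl)-4H-chromen-6-yl]oxy}-2-[2-(4-methoxyphenyl)ethyl]-5,6,7,8-tetrahydro-4H-chromen-4-one
Product: 31 (+)-4'-methoxyaquisinenone G, the (5R,6S,7R,8S)-6,8-dihydroxy-2-[2-(4-methoxyphenyl)ethyl]-5,6,7,8-tetrahydrochromen-4-one whose C7 and C5 are bridged through oxygen to C6' and C7' of 2-(2-phenylethyl)chromen-4-one
Conditions: CSA (0.2 equiv), MeCN (5 mM), 4 Å molecular sieves, rt → 40 °C
Reagents that add atoms: none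
Why: Acid-catalysed SN1 etherification in which C5 ionises to a vinylogous oxocarbenium ion (stabilised through C4a=C8a by O1) and the 7'-phenol, tethered through the C7 ether, can only close the bridge on the face of the C7 oxygen, so C5 is reset to R whatever the diol geometry.

**Compound list** (Ar = 7-(benzyloxy)-4-oxo-2-(2-phenylethyl)-4H-chromen-6-yl)

1 | 5'-bromo-2',4'-dihydroxyacetophenone | CC(=O)c1cc(Br)c(O)cc1O | starting material
2 | 1-[4-(benzyloxy)-5-bromo-2-hydroxyphenyl]ethan-1-one | CC(=O)c1cc(Br)c(OCc2ccccc2)cc1O | intermediate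
3 | ethyl 3-phenylpropanoate | CCOC(=O)CCc1ccccc1 | starting material
4 | 1-[4-(benzyloxy)-5-bromo-2-hydroxyphenyl]-5-phenylpentane-1,3-dione | O=C(CC(=O)CCc1ccccc1)c1cc(Br)c(OCc2ccccc2)cc1O | intermediate
5 | 7-(benzyloxy)-6-bromo-2-(2-phenylethyl)-4H-chromen-4-one | O=c1cc(CCc2ccccc2)oc2cc(OCc3ccccc3)c(Br)cc12 | intermediate
6 | 7-(benzyloxy)-2-(2-phenylethyl)-6-(4,4,5,5-tetramethyl-1,3,2-dioxaborolan-2-yl)-4H-chromen-4-one | CC1(C)OB(OC1(C)C)c1cc2c(=O)cc(CCc3ccccc3)oc2cc1OCc1ccccc1 | intermediate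
7 | 7-(benzyloxy)-6-hydroxy-2-(2-phenylethyl)-4H-chromen-4-one | Oc1cc2c(=O)cc(CCc3ccccc3)oc2cc1OCc1ccccc1 | intermediate
8 | 4-methoxybenzyl bromide | COc1ccc(CBr)cc1 | starting material
9 | 1-(trimethylsilyl)propyne | CC#C[Si](C)(C)C | starting material
10 | [4-(4-methoxyphenyl)but-1-yn-1-yl]trimethylsilane | COc1ccc(CCC#C[Si](C)(C)C)cc1 | intermediate
11 | 1-(but-3-yn-1-yl)-4-methoxybenzene | COc1ccc(CCC#C)cc1 | intermediate
12 | 5-(4-methoxyphenyl)pent-2-ynoic acid | COc1ccc(CCC#CC(=O)O)cc1 | intermediate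
13 | dimethyl D-tartrate, (2S,3S) | COC(=O)[C@@H](O)[C@H](O)C(=O)OC | starting material
14 | dimethyl (2S,3S)-2-(benzyloxy)-3-hydroxybutanedioate | COC(=O)[C@@H](OCc1ccccc1)[C@H](O)C(=O)OC | intermediate
15 | dimethyl (2S,3R)-2-(benzyloxy)-3-[(4-nitrobenzoyl)oxy]butanedioate | COC(=O)[C@@H](OCc1ccccc1)[C@@H](OC(=O)c1ccc(cc1)[N+](=O)[O-])C(=O)OC | intermediate
16 | (2S,3R)-2-(benzyloxy)-3-hydroxybutanedioic acid | OC(=O)[C@@H](OCc1ccccc1)[C@@H](O)C(=O)O | intermediate
17 | (2S,3R)-2-(benzyloxy)-3-hydroxy-4-methoxy-4-oxobutanoic acid | OC(=O)[C@@H](OCc1ccccc1)[C@@H](O)C(=O)OC | intermediate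
18 | 1-tert-butyl 4-methyl (2S,3R)-2-(benzyloxy)-3-hydroxybutanedioate | CC(C)(C)OC(=O)[C@@H](OCc1ccccc1)[C@@H](O)C(=O)OC | intermediate
19 | 1-tert-butyl 4-methyl (2S,3S)-2-(benzyloxy)-3-(ArO)butanedioate | CC(C)(C)OC(=O)[C@@H](OCc1ccccc1)[C@H](Oc1cc2c(=O)cc(CCc3ccccc3)oc2cc1OCc1ccccc1)C(=O)OC | intermediate
20 | (2S,3S)-3-(benzyloxy)-4-tert-butoxy-2-(ArO)-4-oxobutanoic acid | CC(C)(C)OC(=O)[C@@H](OCc1ccccc1)[C@H](Oc1cc2c(=O)cc(CCc3ccccc3)oc2cc1OCc1ccccc1)C(=O)O | intermediate
21 | tert-butyl (2S,3S)-2-(benzyloxy)-3-(ArO)-4-(ethylsulfanyl)-4-oxobutanoate | CC(C)(C)OC(=O)[C@@H](OCc1ccccc1)[C@H](Oc1cc2c(=O)cc(CCc3ccccc3)oc2cc1OCc1ccccc1)C(=O)SCC | intermediate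
22 | (2S,3S)-2-(benzyloxy)-3-(ArO)-4-(ethylsulfanyl)-4-oxobutanoic acid | OC(=O)[C@@H](OCc1ccccc1)[C@H](Oc1cc2c(=O)cc(CCc3ccccc3)oc2cc1OCc1ccccc1)C(=O)SCC | intermediate
23 | acyl Meldrum's acid of 22 (enol form), 5-[(2S,3S)-2-(benzyloxy)-3-(ArO)-4-(ethylsulfanyl)-1-hydroxy-4-oxobutylidene]-2,2-dimethyl-1,3-dioxane-4,6-dione | CC1(C)OC(=O)C(=C(O)[C@@H](OCc2ccccc2)[C@H](Oc2cc3c(=O)cc(CCc4ccccc4)oc3cc2OCc2ccccc2)C(=O)SCC)C(=O)O1 | intermediate
24 | S,S'-diethyl (2S,3S)-3-(benzyloxy)-2-(ArO)-4-oxohexanebis(thioate) | CCSC(=O)CC(=O)[C@@H](OCc1ccccc1)[C@H](Oc1cc2c(=O)cc(CCc3ccccc3)oc2cc1OCc1ccccc1)C(=O)SCC | intermediate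
25 | 5-(4-methoxyphenyl)pent-2-ynoyl chloride | COc1ccc(CCC#CC(=O)Cl)cc1 | intermediate
26 | triacylmethane, S,S'-diethyl (2S,3S)-3-(benzyloxy)-2-(ArO)-5-[5-(4-methoxyphenyl)pent-2-ynoyl]-4-oxohexanebis(thioate), C5 not defined | CCSC(=O)C(C(=O)C#CCCc1ccc(OC)cc1)C(=O)[C@@H](OCc1ccccc1)[C@H](Oc1cc2c(=O)cc(CCc3ccccc3)oc2cc1OCc1ccccc1)C(=O)SCC | intermediate
27 | S-ethyl 2-[(1S,2S)-1-(benzyloxy)-2-(ArO)-3-(ethylsulfanyl)-3-oxopropyl]-6-[2-(4-methoxyphenyl)ethyl]-4-oxo-4H-pyran-3-carbothioate | COc1ccc(CCc2cc(=O)c(C(=O)SCC)c(o2)[C@@H](OCc3ccccc3)[C@H](Oc3cc4c(=O)cc(CCc5ccccc5)oc4cc3OCc3ccccc3)C(=O)SCC)cc1 | intermediate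
28 | 2-[(1S,2S)-1-(benzyloxy)-2-(ArO)-3-oxopropyl]-6-[2-(4-methoxyphenyl)ethyl]-4-oxo-4H-pyran-3-carbaldehyde | COc1ccc(CCc2cc(=O)c(C=O)c(o2)[C@@H](OCc3ccccc3)[C@H](Oc3cc4c(=O)cc(CCc5ccccc5)oc4cc3OCc3ccccc3)C=O)cc1 | intermediate
29 | (5S,6S,7R,8S)-8-(benzyloxy)-7-(ArO)-5,6-dihydroxy-2-[2-(4-methoxyphenyl)ethyl]-5,6,7,8-tetrahydro-4H-chromen-4-one | COc1ccc(CCc2cc(=O)c3c(o2)[C@@H](OCc4ccccc4)[C@H](Oc4cc5c(=O)cc(CCc6ccccc6)oc5cc4OCc4ccccc4)[C@@H](O)[C@H]3O)cc1 | intermediate
30 | (5S,6S,7R,8S)-5,6,8-trihydroxy-7-{[7-hydroxy-4-oxo-2-(2-phenylethyl)-4H-chromen-6-yl]oxy}-2-[2-(4-methoxyphenyl)ethyl]-5,6,7,8-tetrahydro-4H-chromen-4-one | COc1ccc(CCc2cc(=O)c3c(o2)[C@@H](O)[C@H](Oc4cc5c(=O)cc(CCc6ccccc6)oc5cc4O)[C@@H](O)[C@H]3O)cc1 | intermediate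
31 | (+)-4'-methoxyaquisinenone G, (5R,6S,7R,8S) | COc1ccc(CCc2cc(=O)c3c(o2)[C@@H](O)[C@@H]2Oc4cc5c(=O)cc(CCc6ccccc6)oc5cc4O[C@H]3[C@@H]2O)cc1 | target

**Step count**

Total: 21 steps. Longest linear sequence: 15 steps (steps 7–21, from dimethyl D-tartrate 13).

**Steps most likely to fail**

Step 19 (pinacol cyclisation). The ketyl may add to the C6 aldehyde on the face syn to the C7 aryloxy group, or a second electron transfer may expel the C8 benzyloxy or the C7 aryloxy group before the ring closes. The fallback sets out from 28 and comes back at 29. Both aldehydes of 28 are methylenated under non-basic conditions (Zn, CH2Br2, TiCl4, THF/CH2Cl2) to 2-[(1S,2R)-1-(benzyloxy)-2-(ArO)but-3-en-1-yl]-3-ethenyl-6-[2-(4-methoxyphenyl)ethyl]-4H-pyran-4-one F1. Ring-closing metathesis with the second-generation Grubbs catalyst (CH2Cl2, 40 °C) then forms the same C5–C6 bond as an alkene, (7R,8S)-8-(benzyloxy)-7-(ArO)-2-[2-(4-methoxyphenyl)ethyl]-7,8-dihydro-4H-chromen-4-one F2. Dihydroxylation with OsO4 (cat.) and NMO in acetone/H2O should add both hydroxyls to C5=C6 from the face opposite to the allylic C7 aryloxy group, which gives 29.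

Step 21 (bridge closure). The C5 cation may lose a proton or take a hydride from C6 (ketone formation and then aromatisation of the carbocycle), or be trapped by a second molecule, before the phenol closes the seven-membered bridge. The fallback sets out from 30 and comes back at 31 by SN2 chemistry. The cis-5,6-diol is converted into its cyclic orthoacetate (MeC(OMe)3, PPTS, CH2Cl2) and opened with Me3SiCl, which should place chloride at the activated C5 with inversion and give (5R,6R,7S,8S)-5-chloro-8-hydroxy-7-{[7-hydroxy-4-oxo-2-(2-phenylethyl)-4H-chromen-6-yl]oxy}-2-[2-(4-methoxyphenyl)ethyl]-4-oxo-5,6,7,8-tetrahydro-4H-chromen-6-yl acetate F3. K2CO3 in MeOH removes the acetate, and the C6 alkoxide closes the 5,6-epoxy-8-hydroxy-7-{[7-hydroxy-4-oxo-2-(2-phenylethyl)-4H-chromen-6-yl]oxy}-2-[2-(4-methoxyphenyl)ethyl]-5,6,7,8-tetrahydro-4H-chromen-4-one F4 (epoxide oxygen trans to the C7 ether). In the same flask the phenoxide should open the epoxide at C5 from the opposite face to give 31.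

Step 17 (pyranone annulation). O-acylation of the enolate and conjugate addition of chloride or pyridine to the activated alkynoyl chloride may compete with C-acylation, so that triacylmethane 26 does not form cleanly. The fallback sets out from 22 (and from 25, made from 12 as in step 17) and comes back at 27, with the ynone moved into the nucleophile. Acid chloride 25 is added to two equivalents of the lithium enolate of S-ethyl thioacetate (LiHMDS, THF, −78 °C) to give S-ethyl 7-(4-methoxyphenyl)-3-oxohept-4-ynethioate F5. Acid 22 is converted with 1-chloro-N,N,2-trimethylprop-1-en-1-amine (CH2Cl2, 0 °C) into S-ethyl (2S,3S)-3-(benzyloxy)-2-(ArO)-4-chloro-4-oxobutanethioate F6. F6 C-acylates the magnesium enolate of F5 (MgCl2, pyridine, CH2Cl2) to the same triacylmethane 26, and TsOH-catalysed cyclisation gives 27.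

**Further compounds**

F1 | step 19 | 2-[(1S,2R)-1-(benzyloxy)-2-(ArO)but-3-en-1-yl]-3-ethenyl-6-[2-(4-methoxyphenyl)ethyl]-4H-pyran-4-one | COc1ccc(CCc2cc(=O)c(C=C)c(o2)[C@@H](OCc3ccccc3)[C@H](Oc3cc4c(=O)cc(CCc5ccccc5)oc4cc3OCc3ccccc3)C=C)cc1
F2 | step 19 | (7R,8S)-8-(benzyloxy)-7-(ArO)-2-[2-(4-methoxyphenyl)ethyl]-7,8-dihydro-4H-chromen-4-one | COc1ccc(CCc2cc(=O)c3c(o2)[C@@H](OCc4ccccc4)[C@H](Oc4cc5c(=O)cc(CCc6ccccc6)oc5cc4OCc4ccccc4)C=C3)cc1
F3 | step 21 | (5R,6R,7S,8S)-5-chloro-8-hydroxy-7-{[7-hydroxy-4-oxo-2-(2-phenylethyl)-4H-chromen-6-yl]oxy}-2-[2-(4-methoxyphenyl)ethyl]-4-oxo-5,6,7,8-tetrahydro-4H-chromen-6-yl acetate | COc1ccc(CCc2cc(=O)c3c(o2)[C@@H](O)[C@H](Oc4cc5c(=O)cc(CCc6ccccc6)oc5cc4O)[C@@H](OC(C)=O)[C@@H]3Cl)cc1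
F4 | step 21 | 5,6-epoxy-8-hydroxy-7-{[7-hydroxy-4-oxo-2-(2-phenylethyl)-4H-chromen-6-yl]oxy}-2-[2-(4-methoxyphenyl)ethyl]-5,6,7,8-tetrahydro-4H-chromen-4-one, epoxide oxygen trans to the C7 ether | COc1ccc(CCc2cc(=O)c3c(o2)[C@@H](O)[C@H](Oc4cc5c(=O)cc(CCc6ccccc6)oc5cc4O)[C@H]4O[C@@H]34)cc1
F5 | step 17 | S-ethyl 7-(4-methoxyphenyl)-3-oxohept-4-ynethioate | CCSC(=O)CC(=O)C#CCCc1ccc(OC)cc1
F6 | step 17 | S-ethyl (2S,3S)-3-(benzyloxy)-2-(ArO)-4-chloro-4-oxobutanethioate | ClC(=O)[C@@H](OCc1ccccc1)[C@H](Oc1cc2c(=O)cc(CCc3ccccc3)oc2cc1OCc1ccccc1)C(=O)SCC
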